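Time came first: I asked how long partner stands in each flask before it is used.

| flask | substrate | partner | capture agent | remark | time |
|---|---|---|---|---|---|
| Friday's | 0.15 M | 0.15 M | 0.015 M | run made earlier |  |
| Thursday's | 0.30 M | 0.15 M | 0.015 M | run made earlier |  |
| epsilon | 0.15 M (fed, over 2.5 h) | 0.150 M | 0.0150 M | all else is in the flask from the start; the feed brings no volume worth counting | 4.0 h |
| gamma | 0.15 M | 0.150 M | 0.0150 M | everything together at the start | 4.0 h |
| beta | 0.15 M | 0.150 M (fed, over 2.5 h) | 0.0150 M | all else is in the flask from the start; the feed brings no volume worth counting | 4.0 h |
| delta | 0.15 M (in portions, 4, over 2.5 h) | 0.150 M | 0.0150 M | first portion at the start, last at 2.5 h | 4.0 h |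

- Friday's (time / h: double product / %, substrate / %): 0.500: 29.0, 30.5; 1.33: 28.9, 30.2; 2.50: 28.4, 30.3; 4.00: 29.1, 30.2
- Thursday's (time / min: double product / %, substrate / %): 6.00: 8.7, 58.6; 12.0: 8.4, 59.0; 20.0: 8.3, 59.2; 25.0: 8.5, 59.0

(standard deviation of a reading: 0.3 percentage points)

- the best flask by amount of double product, in percent of the substrate charged; "all alike" if 1.5 percentage points covers them all (epsilon / gamma / beta / delta / all alike)
- amount of double product at the end, in percent of the substrate charged, epsilon
- amount of double product at the end, in percent of the substrate charged, gamma
- amount of double product at the end, in percent of the substrate charged, beta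
- amount of double product at the end, in percent of the substrate charged, delta



1. I followed one substrate molecule: reaching double product takes two partner, so the charges set a ceiling of 50.0% of the substrate charged.

2. Partner, the limiting reagent in both runs, did not quite balance. Counting substrate lost plus double product as partner used, I found 1.45% of the charge missing on Friday's run and 0.950% on Thursday's, against a scatter of 0.3 percentage points per reading.

3. Thursday's run had stopped by 6.00 min, while epsilon's feed lasts 2.5 h, which is 25.0 times as long. I did not know how long partner stands in epsilon, so I took the whole feed as a generous guess at that time. Scaling the mean loss by that gave 30.0%: the share of the partner charge gone if it stands through the whole feed, my standing loss.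

4. For epsilon, this lowered the ceiling to 35.0%. Spending the remaining partner at Friday's yield gave a floor of 20.4%.

5. Delta's first portion, at two partner per substrate, can take up to half of the partner, so I expected a smaller standing loss there and placed delta first. Gamma repeats Friday's run, and I expected beta close to it.

6. The forecast differed: epsilon best at 46.5% (range 42% to 50%), gamma 29%, beta 29%, delta 45%, holding that “Feeding substrate into excess partner pushes each molecule through to double”. Its low end stood above my ceiling.

delta gave the most, 36.4%; epsilon gave 31.3%, inside my bracket, gamma 29.0% and beta 28.4%. Epsilon's partner stood at 0% at 2.00 h, earlier than the end of the feed.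

    substrate + partner → first product (k = 4.90 /M/min)
    partner + first product → double product (k = 4.00 /M/min)
    first product + capture agent → trapped intermediate (k = 0.230 /M/min)
    2 partner → self-condensation product (k = 0.0590 /M/min)

Delta held 0.0133 M of self-condensation product at 4.00 h, which is 17.7% of the partner charge. Used as delta's own standing loss, this is less than my 30.0% and puts its ceiling at 41.1%, above the 36.4% it gave.

In a further flask like delta but with 0.060 M of partner, the first portion can take up to 0.0750 M of partner, more than the charge, so I shrank the standing loss back to batch size and reckoned a ceiling of 19.8%. The computed flask gave 15.7%.

(The earlier runs and the new flask stem from a simulated flask with made-up constants, and the scatter is random.)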